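The percentage point of the charge is the unit at this blackboard: every amount below is a fraction of the starting material charged, and a is the fraction of starting material left.

| flask | starting material | reagent | remark | time |
|---|---|---|---|---|
| ash | 0.10 M | 0.18 M | the very flask that is asked about, followed so far |  |
| elm | 0.10 M | 0.36 M | run made earlier |  |
| flask | 0.10 M | 0.180 M |  | 6.0 min |

ash run (percent of the starting material charged)

| time / s | starting material / % | single product / % |
|---|---|---|
| 10.0 | 91 | 6 |
| 15.0 | 82 | 9 |
| 25.0 | 73 | 11 |
| 40.0 | 65 | 10 |
| 60.0 | 57 | 7 |
| 80.0 | 49 | 10 |

elm run (percent of the starting material charged)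

| time / min | starting material / % | single product / % |
|---|---|---|
| 0.417 | 57 | 11 |
| 1.33 | 20 | 7 |
| 2.00 | 13 | 4 |
| 3.00 | 4 | 3 |
| 5.00 | 4 | 2 |
| 6.00 | 0 | 2 |

(standard deviation of a reading: 1.5 percentage points)

- starting material at 6.0 min, in percent of the starting material charged
- single product at 6.0 min, in percent of the starting material charged
- bis adduct at 6.0 min, in percent of the starting material charged



Two colleagues dispute the ash flask. She holds a closed chain: starting material takes reagent to give single product, which takes reagent to give bis adduct. Bis adduct is then whatever the other two leave. At 2 reagents per bis adduct, reagent is the limiting reagent, and her ceiling is 90.0%.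

He points to elm, where single product falls from 7% at 1.33 min to 2% at 6.00 min, a rate of 0.268 min⁻¹. Starting material fell at 0.934 min⁻¹ between 0.417 min and 2.00 min, which is faster. So he supposes a pool: single product plus an unseen form, leaving as bis adduct.

I side with him and carry the selectivity factor s = 0.287, the pool's loss rate over that of starting material. In this picture reagent cancels, and the pool is a to the power s, minus a, over one minus s. Its crest is 60.5%, at a = 17.4%.

Near the crest, each starting material lost costs 1.27 reagents. Elm's first reading, with reagent taken as charged, gives a rate constant of 0.0624 M⁻¹ s⁻¹. Integrating the second-order law, my reckoning for 6.0 min is a = 11.4%, a pool of 59.2% and bis adduct 29.5%.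

The forecast stands with her, at 20% starting material, 5% single product and 75% bis adduct: “The flask is the same charge as ash, with reagent nearly spent by then.”

The flask gives 12.4% starting material, 5.54% single product and 41.9% bis adduct, with 40.2% isomer of the product. That bis adduct exceeds my figure, and the pool of 45.7% is below mine.

    reagent + single product → bis adduct + released group (k = 0.180 M⁻¹ s⁻¹)
    starting material + reagent → single product + released group (k = 0.0670 M⁻¹ s⁻¹)
    single product ⇌ isomer of the product (K = 7.10, k = 0.0440 s⁻¹)

Her chain comes close late: at 60.0 min this flask holds 76.6% bis adduct, with 20.0% isomer of the product. Now carry s to the neighbour flask charged with 0.025 M starting material, which shows a = 2.59% at 6.00 min. The same formula gives a pool of 45.5% and bis adduct 51.9%. That neighbour flask holds a pool of 34.8% and 62.6% bis adduct.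

Readings and results were computed from invented constants, noise included.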